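## The problem

Compound 13 is a resorcinol (ring A) with carbon substituents on three adjacent ring carbons: 4-hydroxybenzyl arms on C4 and C6, a 2-phenylethyl chain on C5 between them, hydroxyls on C1 and C3, and the only ring hydrogen on C2. It has no stereocentre and a mirror plane through C2 and C5, so nothing has to be controlled in space; the difficulty is placing five substituents on one benzene ring with a crowded C4–C5–C6 triad. Electrophilic benzylation of a 5-substituted resorcinol would not solve this, because C2 between the two hydroxyls competes with C4 and C6 and each benzylation makes the ring more reactive. The four phenols make the final compound prone to oxidation, and each arm is a diarylmethane between two electron-rich rings that can ionise at the benzylic carbon in strong acid. The arm phenols are therefore best carried as robust ethers and freed last, under conditions that leave the benzylic C–C bonds alone. Any sp3 stereocentres that appear on the way are transient and may be carried as mixtures. The enabling feature is that ring A, one oxidation level lower, is a cyclohexane-1,3-dione. In that form C1 and C3 are carbonyl carbons, C2 is the methyl group of a methyl ketone, C6 and C5 are the α- and β-carbons of an enone that already carries one arm and the phenethyl chain, and C4 with its arm plus C3 are the central carbon and one ester carbon of a benzylmalonate. Ring A can then be closed by making only the C4–C5 and C2–C3 bonds.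

## Retrosynthesis

**13 to 12.** The two aryl O–H bonds of the arms are traced back to O–CH3. Methyl ethers are preferred to benzyl or silyl ethers because the arms must pass through hydride and alkoxide bases, hot aqueous alkali and acid, and a palladium dehydrogenation above 200 °C in which hydrogen is released. The resorcinol hydroxyls need no protection because they arise directly from the ring-forming chemistry. The forward step must cleave two anisole ethers without breaking an aryl–CH2–aryl bond.

**12 to 11.** No skeletal bond is cut; two hydrogens are added across C4–C5 of ring A, giving the symmetric 4,6-bis(4-methoxybenzyl)-5-(2-phenylethyl)cyclohexane-1,3-dione 11. This is preferred to building the arene by substitution because the 1,3-dicarbonyl pattern fixes the two hydroxyls, and the ring substituents are fixed by connectivity and not by directing effects. The price is three sp3 centres, which do not matter, and one dehydrogenation in the forward direction.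

**11 to 9.** A methoxycarbonyl group is added back at the arm-bearing carbon that becomes C4 of ring A (C1 of 9), via the keto acid 10. This is the retron of a malonate: the extra ester is what makes that carbon nucleophilic. The forward reaction must remove an ester from a quaternary carbon without opening the ring.

**9 to 7 and 3.** The C4–C5 and C2–C3 bonds of ring A are cut, passing through the open-chain adduct 8. This gives the enone 7 (ring A C1, C2, C5, C6 with one arm and the phenethyl chain) and the benzylmalonate 3 (C3, C4 with the other arm). Neighbouring cuts were weighed against this one:
- Reversed polarity (ketone enolate plus alkylidene malonate) would need regioselective enolisation of an unsymmetrical ketone at its more substituted side.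
- Cutting on both sides of C2 moves all the difficulty into a triply substituted glutarate.

The chosen cut gives two achiral partners of 20 and 13 carbons, each with its arm already in place. The forward reaction must push a crowded, reversible conjugate addition forward by coupling it to an irreversible ring closure.

**7 to 5 and 6.** The trisubstituted C=C bond of 7 is cut as a Horner–Wadsworth–Emmons olefination of aldehyde 6 with the α-benzylated β-ketophosphonate 5. A crossed aldol condensation was set aside because it would require enolisation of a methyl ketone at its internal α-carbon and would compete with self-condensation of 6. The olefination fixes the position of the double bond and of the arm unambiguously.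

**5 to 4 and 2; 3 to 1 and 2.** In each case the C–CH2Ar bond is cut. Both arms come from the same electrophile 2, by C-alkylation of the phosphonate anion of 4 and of the malonate anion of 1. Both are one-step operations on commercial materials; the only demand is mono-alkylation.

## Roads not taken

**Alternative 1:** The cut is the ring bond between C5 and a neighbouring arm-bearing carbon, made by aldol folding of an open-chain triketone, (1E)-4-[4-(benzyloxy)benzyl]-9-[4-(benzyloxy)phenyl]-1-phenylnon-1-ene-3,5,7-trione A2. With KOH the C8 methylene of A2 would attack the cinnamoyl carbonyl C3. Dehydration and enolisation would give 4,6-bis[4-(benzyloxy)benzyl]-5-[(E)-2-phenylethenyl]benzene-1,3-diol A1 directly at the aromatic oxidation level. One hydrogenation over Pd/C would then saturate the styrene and remove both benzyl ethers to give 13.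
- Merits: the ring is born aromatic, so no dehydrogenation is needed, and the endgame is a single mild step with no Lewis acid. In these respects it is better than the chosen plan.
- Weak points: in A2 the C4 methine and C6 methylene each lie between two carbonyls and are deprotonated first, so the C8 enolate needed is a minor species. The C6 carbanion can add to the styryl β-carbon C1 to close a different six-membered carbocycle. An enol oxygen can add to C1 or condense to a pyranone. The electrophile is a conjugated, α-branched ketone of low reactivity. A2 itself needs polyanion acylations to assemble.
- Comparison: the chosen plan offsets its longer endgame with partners made in one or two steps from bulk chemicals and with a ring closure that has only one feasible regiochemistry.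

**Alternative 2:** The cut is the two CH2–aryl bonds at the outer ends of the arms, made on an aromatic core. 2,4-Bis(bromomethyl)-1,5-dimethoxy-3-(2-phenylethyl)benzene A4 would couple twice with (4-methoxyphenyl)boronic acid A5 under Pd(OAc)2, a dialkylbiarylphosphine and K3PO4. This gives 1,5-dimethoxy-2,4-bis(4-methoxybenzyl)-3-(2-phenylethyl)benzene A3, and fourfold demethylation would give 13.
- Merits: it is convergent, uses the molecular symmetry, needs no change of oxidation level and forms both bonds by a well-established benzylic Suzuki coupling. If A4 were in hand it would probably be the shortest route, and in this it is better than the chosen plan.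
- Weak points: in A4 each bromomethyl group is ortho and para to a methoxy group, so it ionises easily and can alkylate another molecule of the electron-rich core. Making A4 by twofold electrophilic substitution of a 3,5-dimethoxybibenzyl must also avoid the position between the two methoxy groups and must put the second group onto a ring already crowded next to the phenethyl chain.
- Comparison: the chosen plan offsets this with the fact that every ring position is defined by which carbon of which partner it came from, and that no labile benzylic halide on an activated ring is ever handled.

**Alternative 3:** The cut is on both sides of C2 (C1–C2 and C2–C3), C2 coming from tert-butyl acetate A8. Its lithium enolate, made with LiN(SiMe3)2, would acylate one ester of dimethyl 2,4-bis(4-methoxybenzyl)-3-(2-phenylethyl)pentanedioate A7. The resulting β-keto ester enolate would then close onto the other ester to give tert-butyl 3,5-bis(4-methoxybenzyl)-2,6-dioxo-4-(2-phenylethyl)cyclohexane-1-carboxylate A6. Acid would remove the tert-butyl ester and CO2 and reach 11.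
- Merits: no quaternary carbon is made, the activating ester sits on the doubly activated C2 and leaves under mild acid, and no crowded conjugate addition is needed. In these respects it is better than the chosen plan.
- Weak points: A7 carries the whole C4–C5–C6 triad and needs several steps of its own. Both of its esters are α-branched and flank a branched centre, so they are slow acyl acceptors and are easily enolised by the acetate enolate. The second acylation asks a stabilised β-keto ester anion to attack a hindered ester. The dehydrogenation and demethylation endgame is the same as in the chosen plan, so nothing is saved there.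
- Comparison: the chosen plan offsets its harder ester removal with a far shorter supply of the ring-closure partners and with a ring closure by a reactive methyl ketone enolate.

Key step: step 4

Assumption: compounds 1, 2, 4 and 6 are taken as commercial. The sp3 stereocentres of 5 and 8 to 11 form as mixtures of stereoisomers and are carried on unseparated, since all are destroyed in step 6; their SMILES are written without configuration.

## Route

Step 1
Reactants: 1 dimethyl malonate; 2 4-methoxybenzyl chloride
Product: 3 dimethyl 2-(4-methoxybenzyl)malonate
Conditions: NaH (1 equiv), 1 (2 equiv), THF, 0 °C to 50 °C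
Reagents that add atoms: none
Why: Malonic ester alkylation with a reactive benzylic chloride; the excess of 1 holds back the second alkylation and is distilled off, and an aprotic solvent avoids solvolysis of 2.

Step 2
Reactants: 4 diethyl (2-oxopropyl)phosphonate; 2 4-methoxybenzyl chloride
Product: 5 diethyl [1-(4-methoxyphenyl)-3-oxobutan-2-yl]phosphonate (racemic)
Conditions: NaH (1 equiv), THF/DMF, 0 °C; then 2, rt to 50 °C
Reagents that add atoms: none
Why: C-alkylation of the stabilised β-ketophosphonate anion at the carbon between P=O and C=O; one equivalent of base and a slight excess of 4 limit dialkylation, and the new stereocentre is of no consequence because it becomes sp2 in step 3.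

Step 3
Reactants: 5 diethyl [1-(4-methoxyphenyl)-3-oxobutan-2-yl]phosphonate; 6 3-phenylpropanal
Product: 7 (E)-3-(4-methoxybenzyl)-6-phenylhex-3-en-2-one
Conditions: Ba(OH)2, THF/H2O (40:1), rt; then dilute HCl
Reagents that add atoms: none
Why: Horner–Wadsworth–Emmons olefination of an α-substituted β-ketophosphonate under mild Ba(OH)2 conditions that tolerate an enolisable aldehyde; the E isomer (acetyl trans to the chain) should predominate, and any Z isomer would serve equally in step 4 because the alkene geometry is lost in the conjugate addition.

Step 4
Reactants: 7 (E)-3-(4-methoxybenzyl)-6-phenylhex-3-en-2-one; 3 dimethyl 2-(4-methoxybenzyl)malonate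
Product: 9 methyl 1,3-bis(4-methoxybenzyl)-4,6-dioxo-2-(2-phenylethyl)cyclohexane-1-carboxylate, via Michael adduct 8 (not isolated)
Conditions: NaOMe (1.5 equiv), MeOH, reflux; then aq HCl, 0 °C
Reagents that add atoms: none
Why: This is a Michael–Claisen annulation, the reaction type by which dimedone is made from mesityl oxide and a malonate. Methoxide deprotonates 3 and the malonate anion adds to the β-carbon of 7 (ring A C4–C5 bond) to give the enolate of 8; proton exchange in methanol supplies the methyl ketone enolate, which attacks one malonate ester (ring A C2–C3 bond) in a 6-(enolendo)-exo-trig closure and expels methoxide. The conjugate addition is the crowded and reversible step, since a tertiary carbanion meets a β-carbon next to a branched α-carbon, and it is pulled forward because the closed 1,3-dione is deprotonated at once at C5 of 9 and that enolate does not reopen. Addition in the 1,4-sense is secured by the soft, stabilised nucleophile and by the reversibility of any carbonyl addition. The regiochemistry of closure is secured by ring size, since of the two ketone α-positions of 8 only the methyl group reaches an ester through a six-membered transition state and the other would close a four-membered ring. If the methyl ketone enolate of 7 were acylated by 3 first, the intramolecular conjugate addition that follows would give the same ring. The three sp3 ring stereocentres (C1, C2 and C3 of 9) form without control as a mixture and need none, because all three become sp2 in step 6.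

Step 5
Reactants: 9 methyl 1,3-bis(4-methoxybenzyl)-4,6-dioxo-2-(2-phenylethyl)cyclohexane-1-carboxylate
Product: 11 4,6-bis(4-methoxybenzyl)-5-(2-phenylethyl)cyclohexane-1,3-dione, via keto acid 10 (not isolated)
Conditions: KOH, H2O/1,4-dioxane, reflux; then aq HCl to pH 1, 90 °C
Reagents that add atoms: none
Why: Saponification and decarboxylation of a β-keto ester; in alkali the dione is present as its enolate, which shields the ketone beside the quaternary carbon from retro-Claisen attack while the ester is hydrolysed, and after acidification the β-keto acid 10 loses CO2 through the usual cyclic transition state.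

Step 6
Reactants: 11 4,6-bis(4-methoxybenzyl)-5-(2-phenylethyl)cyclohexane-1,3-dione
Product: 12 4,6-bis(4-methoxybenzyl)-5-(2-phenylethyl)benzene-1,3-diol
Conditions: 10% Pd/C, triglyme, 200 °C, N2 stream
Reagents that add atoms: none
Why: Catalytic dehydrogenation of a cyclohexane-1,3-dione to a resorcinol over palladium on carbon; only one C–C bond has to be dehydrogenated, aromatisation is the driving force, the gas stream removes the hydrogen, and the anisole ethers and benzylic methylenes are inert under these conditions.

Step 7
Reactants: 12 4,6-bis(4-methoxybenzyl)-5-(2-phenylethyl)benzene-1,3-diol
Product: 13 4,6-bis(4-hydroxybenzyl)-5-(2-phenylethyl)benzene-1,3-diol (CNP0361781.0)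
Conditions: BBr3 (excess), CH2Cl2, −78 °C to rt; then H2O
Reagents that add atoms: none
Why: Lewis-acid cleavage of aryl methyl ethers with BBr3 by bromide attack at the methyl group of the boron-bound ether; the free resorcinol hydroxyls are converted to borates during the reaction, which lowers the electron density of ring A and protects the diarylmethane bonds from acid-induced cleavage.

## Compound list

1 | dimethyl malonate | COC(=O)CC(=O)OC | starting material
2 | 4-methoxybenzyl chloride | COc1ccc(CCl)cc1 | starting material
3 | dimethyl 2-(4-methoxybenzyl)malonate | COC(=O)C(Cc1ccc(OC)cc1)C(=O)OC | intermediate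
4 | diethyl (2-oxopropyl)phosphonate | CCOP(=O)(CC(C)=O)OCC | starting material
5 | diethyl [1-(4-methoxyphenyl)-3-oxobutan-2-yl]phosphonate (racemic) | CCOP(=O)(OCC)C(Cc1ccc(OC)cc1)C(C)=O | intermediate
6 | 3-phenylpropanal | O=CCCc1ccccc1 | starting material
7 | (E)-3-(4-methoxybenzyl)-6-phenylhex-3-en-2-one | CC(=O)/C(Cc1ccc(OC)cc1)=C/CCc1ccccc1 | intermediate
8 | dimethyl 2-(4-methoxybenzyl)-2-[4-(4-methoxybenzyl)-5-oxo-1-phenylhexan-3-yl]malonate (Michael adduct, formed in the flask, mixture of stereoisomers) | COC(=O)C(Cc1ccc(OC)cc1)(C(=O)OC)C(CCc1ccccc1)C(Cc1ccc(OC)cc1)C(C)=O | intermediate
9 | methyl 1,3-bis(4-methoxybenzyl)-4,6-dioxo-2-(2-phenylethyl)cyclohexane-1-carboxylate (mixture of stereoisomers) | COC(=O)C1(Cc2ccc(OC)cc2)C(CCc2ccccc2)C(Cc2ccc(OC)cc2)C(=O)CC1=O | intermediate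
10 | 1,3-bis(4-methoxybenzyl)-4,6-dioxo-2-(2-phenylethyl)cyclohexane-1-carboxylic acid (keto acid, formed in the flask, mixture of stereoisomers) | OC(=O)C1(Cc2ccc(OC)cc2)C(CCc2ccccc2)C(Cc2ccc(OC)cc2)C(=O)CC1=O | intermediate
11 | 4,6-bis(4-methoxybenzyl)-5-(2-phenylethyl)cyclohexane-1,3-dione (mixture of stereoisomers) | COc1ccc(CC2C(=O)CC(=O)C(Cc3ccc(OC)cc3)C2CCc2ccccc2)cc1 | intermediate
12 | 4,6-bis(4-methoxybenzyl)-5-(2-phenylethyl)benzene-1,3-diol | COc1ccc(Cc2c(O)cc(O)c(Cc3ccc(OC)cc3)c2CCc2ccccc2)cc1 | intermediate
13 | 4,6-bis(4-hydroxybenzyl)-5-(2-phenylethyl)benzene-1,3-diol (CNP0361781.0) | Oc1ccc(Cc2c(O)cc(O)c(Cc3ccc(O)cc3)c2CCc2ccccc2)cc1 | target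

## Step count and risk

Total step count: 7. Longest linear sequence: 6 steps (steps 2, 3, 4, 5, 6, 7, from 4 to 13); step 1 is a one-step branch that joins at step 4.

**Step 4 (key step).** The most likely failure is that the conjugate addition does not advance. The equilibrium between the tertiary malonate anion and the α-branched enone may lie on the side of the components, with reversal faster than ring closure. Meanwhile methoxide could slowly divert 7 by γ-deprotonation and deconjugation or by self-condensation through its methyl ketone enolate. The fallback takes the second arm off the nucleophile and introduces it after the ring is closed. Setting out from 7 and 1, the same annulation with the unsubstituted and much less hindered malonate (NaOMe, MeOH, reflux) should pass through dimethyl 2-[4-(4-methoxybenzyl)-5-oxo-1-phenylhexan-3-yl]malonate F1 and give methyl 3-(4-methoxybenzyl)-4,6-dioxo-2-(2-phenylethyl)cyclohexane-1-carboxylate F2. Its dianion (LiN(i-Pr)2, 2.2 equiv, THF, −78 to 0 °C) is formed by deprotonation first between the two ketones and then at the ester-bearing carbon. It should be alkylated by 2 at the latter, more basic site (γ-alkylation of a β-dicarbonyl dianion), which brings the route back at 9.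

**Step 6.** The most likely failure is hydrogen transfer on the catalyst. The hydrogen set free may reduce part of the dione and lead to loss of one oxygen function. Alternatively the dehydrogenation may stall because the three adjacent substituents keep the ring from lying flat on the metal. The fallback is a stepwise, stoichiometric oxidation setting out from 11.
- MeOH with catalytic TsOH at reflux should give the enol ether 3-methoxy-4,6-bis(4-methoxybenzyl)-5-(2-phenylethyl)cyclohex-2-en-1-one F3, a single constitution because 11 is symmetric.
- Kinetic deprotonation at C6 with LiN(i-Pr)2 at −78 °C and trapping with PhSeBr should give 3-methoxy-4,6-bis(4-methoxybenzyl)-5-(2-phenylethyl)-6-(phenylselanyl)cyclohex-2-en-1-one F4.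
- H2O2 should oxidise it to 3-methoxy-4,6-bis(4-methoxybenzyl)-5-(2-phenylethyl)-6-(phenylseleninyl)cyclohex-2-en-1-one F5.
- Syn-elimination of F5 and tautomerisation of the resulting dienone should give 5-methoxy-2,4-bis(4-methoxybenzyl)-3-(2-phenylethyl)phenol F6.
- BBr3 in CH2Cl2, as in step 7 but with one more equivalent, should then cleave all three methyl ethers. This fallback returns to the route at 13 and passes 12 by.

**Step 5.** The most likely failure is ring opening by retro-Claisen attack of hydroxide at the ketone beside the quaternary carbon. This becomes competitive because the ester carbonyl sits on a fully substituted carbon and is hydrolysed slowly. The fallback avoids attack at any carbonyl. Setting out from 9, a Krapcho dealkoxycarbonylation (LiCl, wet DMSO, 150 °C) should remove the ester methyl group by chloride attack at carbon. The carboxylate of 10 formed this way loses CO2 at the reaction temperature, and the route is rejoined at 11. This fallback makes no compound outside the compound list (entry F0).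

## Further compounds

F1 | step 4 | dimethyl 2-[4-(4-methoxybenzyl)-5-oxo-1-phenylhexan-3-yl]malonate | COC(=O)C(C(=O)OC)C(CCc1ccccc1)C(Cc1ccc(OC)cc1)C(C)=O
F2 | step 4 | methyl 3-(4-methoxybenzyl)-4,6-dioxo-2-(2-phenylethyl)cyclohexane-1-carboxylate | COC(=O)C1C(CCc2ccccc2)C(Cc2ccc(OC)cc2)C(=O)CC1=O
F3 | step 6 | 3-methoxy-4,6-bis(4-methoxybenzyl)-5-(2-phenylethyl)cyclohex-2-en-1-one | COC1=CC(=O)C(Cc2ccc(OC)cc2)C(CCc2ccccc2)C1Cc1ccc(OC)cc1
F4 | step 6 | 3-methoxy-4,6-bis(4-methoxybenzyl)-5-(2-phenylethyl)-6-(phenylselanyl)cyclohex-2-en-1-one | COC1=CC(=O)C(Cc2ccc(OC)cc2)([Se]c2ccccc2)C(CCc2ccccc2)C1Cc1ccc(OC)cc1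
F5 | step 6 | 3-methoxy-4,6-bis(4-methoxybenzyl)-5-(2-phenylethyl)-6-(phenylseleninyl)cyclohex-2-en-1-one | COC1=CC(=O)C(Cc2ccc(OC)cc2)([Se](=O)c2ccccc2)C(CCc2ccccc2)C1Cc1ccc(OC)cc1
F6 | step 6 | 5-methoxy-2,4-bis(4-methoxybenzyl)-3-(2-phenylethyl)phenol | COc1cc(O)c(Cc2ccc(OC)cc2)c(CCc2ccccc2)c1Cc1ccc(OC)cc1
F0 | step 5 | none | none
A1 | alternative 1 | 4,6-bis[4-(benzyloxy)benzyl]-5-[(E)-2-phenylethenyl]benzene-1,3-diol | Oc1cc(O)c(Cc2ccc(OCc3ccccc3)cc2)c(/C=C/c2ccccc2)c1Cc1ccc(OCc2ccccc2)cc1
A2 | alternative 1 | (1E)-4-[4-(benzyloxy)benzyl]-9-[4-(benzyloxy)phenyl]-1-phenylnon-1-ene-3,5,7-trione | O=C(/C=C/c1ccccc1)C(Cc1ccc(OCc2ccccc2)cc1)C(=O)CC(=O)CCc1ccc(OCc2ccccc2)cc1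
A3 | alternative 2 | 1,5-dimethoxy-2,4-bis(4-methoxybenzyl)-3-(2-phenylethyl)benzene | COc1ccc(Cc2c(OC)cc(OC)c(Cc3ccc(OC)cc3)c2CCc2ccccc2)cc1
A4 | alternative 2 | 2,4-bis(bromomethyl)-1,5-dimethoxy-3-(2-phenylethyl)benzene | COc1cc(OC)c(CBr)c(CCc2ccccc2)c1CBr
A5 | alternative 2 | (4-methoxyphenyl)boronic acid | COc1ccc(B(O)O)cc1
A6 | alternative 3 | tert-butyl 3,5-bis(4-methoxybenzyl)-2,6-dioxo-4-(2-phenylethyl)cyclohexane-1-carboxylate | CC(C)(C)OC(=O)C1C(=O)C(Cc2ccc(OC)cc2)C(CCc2ccccc2)C(Cc2ccc(OC)cc2)C1=O
A7 | alternative 3 | dimethyl 2,4-bis(4-methoxybenzyl)-3-(2-phenylethyl)pentanedioate | COC(=O)C(Cc1ccc(OC)cc1)C(CCc1ccccc1)C(Cc1ccc(OC)cc1)C(=O)OC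
A8 | alternative 3 | tert-butyl acetate | CC(=O)OC(C)(C)C
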